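**Retrosynthetic overview**

- Rings B (dihydropyranone) and C (butyrolactone) are closed together in the last operation. The target is cut at the C3=C4 olefin and at both lactone C(=O)–O bonds, giving a trans-fused bicyclic lactol (C6–O held as a γ-lactone; aldehyde and CH2OH held as a lactol) and an α-alkylated Z-selective phosphonoacetate that carries ring A.
- The bicyclic lactol comes from an anti-2-vinyl-1,3-diol (vinyl → CH2C(=O)). Its two stereocentres are set at once by iridium-catalysed (hydroxymethyl)allylation of 3,3-diethoxypropan-1-ol with vinyl ethylene carbonate.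
- The phosphonate comes from an E-homoallylic iodide, made by zirconium-catalysed carboalumination of the alkyne derived from dihydro-β-ionone.
- Ring order: ring A is bought; a temporary pyran acetal and a temporary γ-lactone are formed on the way; ring C and then ring B form last, in one pot.

Assumption: the iridium catalyst bearing (S)-SEGPHOS is taken to give the (3R,4R)-diol; if the facial sense is the opposite one, (R)-SEGPHOS is used and nothing else changes.

**Step 1**
Reactants: 1 3,3-diethoxypropan-1-ol; 2 4-vinyl-1,3-dioxolan-2-one (vinyl ethylene carbonate, racemic)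
Product: 4 (3R,4R)-1,1-diethoxy-4-(hydroxymethyl)hex-5-en-3-ol, via 3,3-diethoxypropanal 3 (not isolated)
Conditions: [Ir(cod)Cl]2 (2.5 mol %), (S)-SEGPHOS (5 mol %), 4-cyano-3-nitrobenzoic acid (10 mol %), K3PO4 (10 mol %), 2 (2 equiv), THF, 90 °C
Reagents that add atoms: none
Why: Iridium-catalysed transfer-hydrogenative carbonyl (hydroxymethyl)allylation (Krische-type redox-triggered coupling), in which the catalyst dehydrogenates 1 to aldehyde 3, ionises 2 with loss of CO2 to an E-configured hydroxymethyl-allyl iridium nucleophile and adds it to 3 through a closed chair transition state, so the anti relationship comes from the allyl geometry and the absolute configuration of both new stereocentres from the chiral ligand.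

**Step 2**
Reactants: 4 (3R,4R)-1,1-diethoxy-4-(hydroxymethyl)hex-5-en-3-ol
Product: 5 (4R,5R)-2-ethoxy-5-vinyltetrahydro-2H-pyran-4-ol (mixture of anomers)
Conditions: PPTS (5 mol %), CH2Cl2, 23 °C
Reagents that add atoms: none
Why: Acid-catalysed intramolecular transacetalisation, in which only the primary hydroxyl can reach the acetal carbon through a six-membered ring, so the aldehyde and the primary alcohol are masked together while the secondary hydroxyl stays free and no existing stereocentre is touched (the anomeric centre is of no consequence).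

**Step 3**
Reactants: 5 (4R,5R)-2-ethoxy-5-vinyltetrahydro-2H-pyran-4-ol
Product: 7 (4R,5R)-2-ethoxy-5-(2-hydroxyethyl)tetrahydro-2H-pyran-4-ol, via O,B-bis(9-BBN) adduct 6 (not isolated)
Conditions: 9-BBN (2.3 equiv), THF, 0 → 23 °C; then NaOH, H2O2, H2O, 0 → 23 °C
Reagents that add atoms: hydrogen peroxide, OO
Why: Anti-Markovnikov hydroboration–oxidation, in which the bulky borane places boron on the terminal vinyl carbon (the free hydroxyl is only converted to its borinate) and alkaline peroxide replaces boron by hydroxyl with both stereocentres untouched.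

**Step 4**
Reactants: 7 (4R,5R)-2-ethoxy-5-(2-hydroxyethyl)tetrahydro-2H-pyran-4-ol
Product: 9 (3aR,7aR)-6-ethoxyhexahydro-2H-furo[3,2-c]pyran-2-one (trans-fused, mixture of anomers), via lactol 8 (not isolated)
Conditions: TEMPO (0.2 equiv), PhI(OAc)2 (2.5 equiv), CH2Cl2, 23 °C
Reagents that add atoms: none
Why: TEMPO/PhI(OAc)2 oxidative lactonisation, in which the oxoammonium species oxidises only the primary alcohol, the aldehyde is trapped by the single free (secondary) hydroxyl as lactol 8 and this is oxidised on to the γ-lactone, so the C6 oxygen is stored as a lactone and no stereocentre changes.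

**Step 5**
Reactants: 9 (3aR,7aR)-6-ethoxyhexahydro-2H-furo[3,2-c]pyran-2-one
Product: 10 (3aR,7aR)-6-hydroxyhexahydro-2H-furo[3,2-c]pyran-2-one (bicyclic lactol, mixture of anomers)
Conditions: AcOH/H2O (4:1), 45 °C
Reagents that add atoms: water, O
Why: Mild acid hydrolysis of a 2-deoxy-glycoside-type acetal, which is far more labile than the γ-lactone, releases the lactol (masked aldehyde plus masked primary alkoxide) without touching the two stereocentres.

**Step 6**
Reactants: 11 dihydro-β-ionone, 4-(2,6,6-trimethylcyclohex-1-en-1-yl)butan-2-one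
Product: 13 2-(but-3-yn-1-yl)-1,3,3-trimethylcyclohex-1-ene, via enol phosphate 12 (not isolated)
Conditions: LiN(i-Pr)2 (1.05 equiv), THF, −78 °C; ClP(O)(OEt)2, −78 → 23 °C; then LiN(i-Pr)2 (2.3 equiv), −78 → 23 °C
Reagents that add atoms: none
Why: Negishi's one-pot methyl ketone to terminal alkyne conversion, by kinetic deprotonation at the methyl group, O-phosphorylation to enol phosphate 12 and base-induced β-elimination of diethyl phosphate.

**Step 7**
Reactants: 13 2-(but-3-yn-1-yl)-1,3,3-trimethylcyclohex-1-ene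
Product: 16 (3E)-4-methyl-6-(2,6,6-trimethylcyclohex-1-en-1-yl)hex-3-en-1-ol, via alkenylalane 14 (not isolated), via lithium aluminate 15 (not isolated)
Conditions: Me3Al (2.0 equiv), Cp2ZrCl2 (0.2 equiv), CH2Cl2, 0 → 23 °C; evaporate, hexane; n-BuLi, −78 → 0 °C; ethylene oxide, THF, 0 → 23 °C
Reagents that add atoms: trimethylaluminium, C[Al](C)C; ethylene oxide, C1CO1
Why: Zirconium-catalysed carboalumination (Negishi) adds methyl and aluminium syn across the alkyne with the metal at the terminus, which fixes the E-trisubstituted olefin, and the derived aluminate 15 opens ethylene oxide with retention of olefin geometry.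

**Step 8**
Reactants: 16 (3E)-4-methyl-6-(2,6,6-trimethylcyclohex-1-en-1-yl)hex-3-en-1-ol
Product: 17 2-[(3E)-6-iodo-3-methylhex-3-en-1-yl]-1,3,3-trimethylcyclohex-1-ene
Conditions: I2, PPh3, imidazole, CH2Cl2, 0 → 23 °C
Reagents that add atoms: iodine, II
Why: Appel-type iodination, in which iodide displaces the primary oxyphosphonium group by SN2 without touching either olefin.

**Step 9**
Reactants: 17 2-[(3E)-6-iodo-3-methylhex-3-en-1-yl]-1,3,3-trimethylcyclohex-1-ene; 18 ethyl 2-(diphenoxyphosphoryl)acetate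
Product: 19 ethyl (5E)-2-(diphenoxyphosphoryl)-6-methyl-8-(2,6,6-trimethylcyclohex-1-en-1-yl)oct-5-enoate (racemic at C2)
Conditions: 18 (1.5 equiv), NaH, DMSO, 23 → 50 °C
Reagents that add atoms: none
Why: SN2 C-alkylation of the sodium salt of the Ando phosphonoacetate by the primary iodide (phosphonate in excess to suppress dialkylation) gives the α-alkylated Z-selective olefination reagent, whose new stereocentre is racemic and is destroyed in step 10.

**Step 10**
Reactants: 10 (3aR,7aR)-6-hydroxyhexahydro-2H-furo[3,2-c]pyran-2-one; 19 ethyl (5E)-2-(diphenoxyphosphoryl)-6-methyl-8-(2,6,6-trimethylcyclohex-1-en-1-yl)oct-5-enoate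
Product: 22 (6R)-3-[(3E)-4-methyl-6-(2,6,6-trimethylcyclohex-1-en-1-yl)hex-3-en-1-yl]-6-[(3R)-5-oxotetrahydrofuran-3-yl]-5,6-dihydro-2H-pyran-2-one, via Z-enoate lactone 20 (not isolated), via hydroxy ester 21 (not isolated)
Conditions: 19 (1.3 equiv), NaH (2.4 equiv), THF, −78 → 0 °C; then CSA (3 equiv), PhMe, 60 °C, one pot
Reagents that add atoms: none
Why: Proposed new method: Ando-type Z-selective Horner–Wadsworth–Emmons olefination of the open hydroxy-aldehyde form of lactol 10 gives Z-enoate 20 and frees the primary hydroxyl, which takes over the lactone acyl group by O-to-O acyl migration (translactonisation, known for β-(hydroxymethyl)-γ-butyrolactones) to close ring C in 21, whose liberated C6 hydroxyl then closes on the cis-disposed ethyl ester to ring B with loss of ethanol, the sequence being driven by formation of the second ring and closest to the known Z-selective olefination–lactonisation route from β-hydroxy aldehydes to 5,6-dihydropyran-2-ones, while no bond to either stereocentre is broken so both are retained.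

**Compound list**

1 | 3,3-diethoxypropan-1-ol | OCCC(OCC)OCC | starting material
2 | 4-vinyl-1,3-dioxolan-2-one (racemic) | C=CC1COC(=O)O1 | starting material
3 | 3,3-diethoxypropanal | CCOC(CC=O)OCC | intermediate (not isolated)
4 | (3R,4R)-1,1-diethoxy-4-(hydroxymethyl)hex-5-en-3-ol | CCOC(OCC)C[C@@H](O)[C@@H](CO)C=C | intermediate
5 | (4R,5R)-2-ethoxy-5-vinyltetrahydro-2H-pyran-4-ol (anomeric mixture) | CCOC1C[C@@H](O)[C@H](C=C)CO1 | intermediate
6 | O,B-bis(9-BBN) adduct of 5: 9-BBN borinate of the C4 hydroxyl, B-alkyl-9-BBN at the former vinyl terminus | CCOC1C[C@@H](OB2C3CCCC2CCC3)[C@H](CCB2C3CCCC2CCC3)CO1 | intermediate (not isolated)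
7 | (4R,5R)-2-ethoxy-5-(2-hydroxyethyl)tetrahydro-2H-pyran-4-ol | CCOC1C[C@@H](O)[C@H](CCO)CO1 | intermediate
8 | (3aR,7aR)-6-ethoxyhexahydro-2H-furo[3,2-c]pyran-2-ol (lactol) | CCOC1C[C@H]2OC(O)C[C@@H]2CO1 | intermediate (not isolated)
9 | (3aR,7aR)-6-ethoxyhexahydro-2H-furo[3,2-c]pyran-2-one | CCOC1C[C@H]2OC(=O)C[C@@H]2CO1 | intermediate
10 | (3aR,7aR)-6-hydroxyhexahydro-2H-furo[3,2-c]pyran-2-one | OC1C[C@H]2OC(=O)C[C@@H]2CO1 | intermediate
11 | dihydro-β-ionone, 4-(2,6,6-trimethylcyclohex-1-en-1-yl)butan-2-one | CC(=O)CCC1=C(C)CCCC1(C)C | starting material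
12 | diethyl 4-(2,6,6-trimethylcyclohex-1-en-1-yl)but-1-en-2-yl phosphate | C=C(CCC1=C(C)CCCC1(C)C)OP(=O)(OCC)OCC | intermediate (not isolated)
13 | 2-(but-3-yn-1-yl)-1,3,3-trimethylcyclohex-1-ene | C#CCCC1=C(C)CCCC1(C)C | intermediate
14 | dimethyl[(1E)-2-methyl-4-(2,6,6-trimethylcyclohex-1-en-1-yl)but-1-en-1-yl]aluminium | C[Al](C)/C=C(\C)CCC1=C(C)CCCC1(C)C | intermediate (not isolated)
15 | lithium butyl(dimethyl)[(1E)-2-methyl-4-(2,6,6-trimethylcyclohex-1-en-1-yl)but-1-en-1-yl]aluminate | [Li+].CCCC[Al-](C)(C)/C=C(\C)CCC1=C(C)CCCC1(C)C | intermediate (not isolated)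
16 | (3E)-4-methyl-6-(2,6,6-trimethylcyclohex-1-en-1-yl)hex-3-en-1-ol | OCC/C=C(\C)CCC1=C(C)CCCC1(C)C | intermediate
17 | 2-[(3E)-6-iodo-3-methylhex-3-en-1-yl]-1,3,3-trimethylcyclohex-1-ene | ICC/C=C(\C)CCC1=C(C)CCCC1(C)C | intermediate
18 | ethyl 2-(diphenoxyphosphoryl)acetate | CCOC(=O)CP(=O)(Oc1ccccc1)Oc1ccccc1 | starting material
19 | ethyl (5E)-2-(diphenoxyphosphoryl)-6-methyl-8-(2,6,6-trimethylcyclohex-1-en-1-yl)oct-5-enoate (racemic at C2) | CCOC(=O)C(CC/C=C(\C)CCC1=C(C)CCCC1(C)C)P(=O)(Oc1ccccc1)Oc1ccccc1 | intermediate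
20 | ethyl (2Z,5E)-2-{2-[(2R,3R)-3-(hydroxymethyl)-5-oxotetrahydrofuran-2-yl]ethylidene}-6-methyl-8-(2,6,6-trimethylcyclohex-1-en-1-yl)oct-5-enoate | CCOC(=O)/C(CC/C=C(\C)CCC1=C(C)CCCC1(C)C)=C\C[C@H]2OC(=O)C[C@@H]2CO | intermediate (not isolated)
21 | ethyl (2Z,5E)-2-{(3R)-3-hydroxy-3-[(3R)-5-oxotetrahydrofuran-3-yl]propylidene}-6-methyl-8-(2,6,6-trimethylcyclohex-1-en-1-yl)oct-5-enoate | CCOC(=O)/C(CC/C=C(\C)CCC1=C(C)CCCC1(C)C)=C\C[C@@H](O)[C@H]2COC(=O)C2 | intermediate (not isolated)
22 | (6R)-3-[(3E)-4-methyl-6-(2,6,6-trimethylcyclohex-1-en-1-yl)hex-3-en-1-yl]-6-[(3R)-5-oxotetrahydrofuran-3-yl]-5,6-dihydro-2H-pyran-2-one | CC1=C(CC/C(C)=C/CCC2=CC[C@H]([C@H]3COC(=O)C3)OC2=O)C(C)(C)CCC1 | target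

**Totals**

Total steps: 10. Longest linear sequence: 6 (steps 1, 2, 3, 4, 5, 10); the side-chain branch is 5 (steps 6, 7, 8, 9, 10).

**Three steps most likely to fail**

Step 10. The hindered α-alkyl phosphonate may olefinate the lactol slowly or with imperfect Z-selectivity. The freed alkoxide may add back to the enoate (oxa-Michael), or the β-acyloxy aldehyde may eliminate. The fallback sets out from 10 and 17 and returns at 22. Lactol 10 is olefinated with the small commercial reagent methyl 2-[bis(2,2,2-trifluoroethoxy)phosphoryl]acetate (KN(SiMe3)2, 18-crown-6, THF, −78 °C; then CSA, PhMe, 60 °C). This runs the acyl shift and lactonisation on an unhindered Z-enoate and gives (6R)-6-[(3R)-5-oxotetrahydrofuran-3-yl]-5,6-dihydro-2H-pyran-2-one F1. α-Iodination (I2, pyridine, CH2Cl2) gives (6R)-3-iodo-6-[(3R)-5-oxotetrahydrofuran-3-yl]-5,6-dihydro-2H-pyran-2-one F2. Iodide 17 is converted with zinc dust and LiCl in THF into iodo[(3E)-4-methyl-6-(2,6,6-trimethylcyclohex-1-en-1-yl)hex-3-en-1-yl]zinc F3. Negishi coupling of F2 with F3 (PdCl2(dppf), THF, 23 °C) gives 22. The side chain is thus attached by sp2–sp3 cross-coupling after ring formation instead of being carried in the phosphonate.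

Step 1. The transient β,β-dialkoxy aldehyde 3 may lose ethanol under the basic, hot conditions, or the diastereo- and enantioselectivity may be lower than for simple alcohols. The fallback sets out from 1 and returns at 4. Alcohol 1 is oxidised (SO3·pyridine, DMSO, i-Pr2NEt, 0 °C) to aldehyde 3, here isolated and used cold. An Evans syn-aldol with the boron dienolate of (4S)-4-benzyl-3-[(2E)-but-2-enoyl]-1,3-oxazolidin-2-one (Bu2BOTf, Et3N, CH2Cl2, −78 → 0 °C, α-attack) gives (4S)-4-benzyl-3-[(2S,3R)-5,5-diethoxy-3-hydroxy-2-vinylpentanoyl]-1,3-oxazolidin-2-one F4. LiBH4 (THF, MeOH, 0 °C) cleaves the auxiliary reductively to 4. Stereocontrol then comes from a stoichiometric auxiliary and a closed boron transition state instead of the catalyst.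

Step 4. Closure of the trans-fused lactol may be slow, leaving a hydroxy aldehyde or giving over-oxidation. The fallback sets out from 4 and returns at 10. The primary hydroxyl of 4 is silylated (TBSCl, imidazole, CH2Cl2, 0 °C) to (3R,4R)-4-{[tert-butyl(dimethyl)silyl]oxymethyl}-1,1-diethoxyhex-5-en-3-ol F5. 9-BBN followed by NaOH/H2O2 gives (3R,4R)-3-{[tert-butyl(dimethyl)silyl]oxymethyl}-6,6-diethoxyhexane-1,4-diol F6. TEMPO/PhI(OAc)2 closes the unstrained monocyclic lactone (4R,5R)-4-{[tert-butyl(dimethyl)silyl]oxymethyl}-5-(2,2-diethoxyethyl)dihydrofuran-2(3H)-one F7. Aqueous HCl in THF removes the silyl ether and the acetal together, and the hydroxy aldehyde closes to 10.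

**Further compounds**

F1 | step 10 | (6R)-6-[(3R)-5-oxotetrahydrofuran-3-yl]-5,6-dihydro-2H-pyran-2-one | O=C1C=CC[C@H]([C@H]2COC(=O)C2)O1
F2 | step 10 | (6R)-3-iodo-6-[(3R)-5-oxotetrahydrofuran-3-yl]-5,6-dihydro-2H-pyran-2-one | O=C1C(I)=CC[C@H]([C@H]2COC(=O)C2)O1
F3 | step 10 | iodo[(3E)-4-methyl-6-(2,6,6-trimethylcyclohex-1-en-1-yl)hex-3-en-1-yl]zinc | I[Zn]CC/C=C(\C)CCC1=C(C)CCCC1(C)C
F4 | step 1 | (4S)-4-benzyl-3-[(2S,3R)-5,5-diethoxy-3-hydroxy-2-vinylpentanoyl]-1,3-oxazolidin-2-one | CCOC(OCC)C[C@@H](O)[C@H](C=C)C(=O)N1[C@@H](Cc2ccccc2)COC1=O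
F5 | step 4 | (3R,4R)-4-{[tert-butyl(dimethyl)silyl]oxymethyl}-1,1-diethoxyhex-5-en-3-ol | CCOC(OCC)C[C@@H](O)[C@@H](CO[Si](C)(C)C(C)(C)C)C=C
F6 | step 4 | (3R,4R)-3-{[tert-butyl(dimethyl)silyl]oxymethyl}-6,6-diethoxyhexane-1,4-diol | CCOC(OCC)C[C@@H](O)[C@@H](CO[Si](C)(C)C(C)(C)C)CCO
F7 | step 4 | (4R,5R)-4-{[tert-butyl(dimethyl)silyl]oxymethyl}-5-(2,2-diethoxyethyl)dihydrofuran-2(3H)-one | CCOC(OCC)C[C@H]1OC(=O)C[C@@H]1CO[Si](C)(C)C(C)(C)C
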